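The runs come from a simulation for substances that don't exist; the scatter is artificial.

Before any constant is fitted, I ask which of the given numbers Tuesday's flask can feel at all. Here J is the substrate, X the reagent, E the product and G the catalyst.

| flask | J | X | G | time |
|---|---|---|---|---|
| Thursday's | 80.0 mM | 88.0 mM | 4.00 mM |  |
| Saturday's | 40.0 mM | 48.0 mM | 4.00 mM |  |
| Monday's | 240 mM | 88.0 mM | 4.00 mM |  |
| Wednesday's | 80.0 mM | 88.0 mM | 8.00 mM |  |
| Tuesday's | 400 mM | 440 mM | 4.00 mM | 36 h |

| Thursday's run: time / h | Thursday's run: [E] / mM | Saturday's run: time / h | Saturday's run: [E] / mM | Monday's run: time / h | Monday's run: [E] / mM | Wednesday's run: time / h | Wednesday's run: [E] / mM |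
|---|---|---|---|---|---|---|---|
| 1.4 | 4.4 | 1.4 | 1.6 | 1.4 | 8.6 | 1.4 | 11.0 |
| 2.3 | 7.3 | 2.3 | 2.6 | 2.3 | 10.9 | 2.3 | 15.9 |
| 3.6 | 9.5 | 3.6 | 2.9 | 3.6 | 15.1 | 3.6 | 20.0 |
| 5.7 | 14.1 | 5.7 | 4.8 | 5.7 | 18.8 | 5.7 | 28.0 |
| 9.1 | 15.9 | 9.1 | 7.0 | 9.1 | 22.0 | 9.1 | 35.3 |
| 14 | 19.5 | 14 | 9.2 | 14 | 24.4 | 14 | 41.4 |
| 23 | 23.8 | 23 | 11.8 | 23 | 25.3 | 23 | 46.2 |
| 36 | 26.8 | 36 | 12.9 | 36 | 24.0 | 36 | 48.7 |

(scatter of a reading: 0.8 mM)

- Overall: J + X -> E, with G as catalyst.
- Constant volume, constant temperature.
- What is held in complexes is read along with the free species.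
- "The second partner" is X.
- An order is taken over about fifteen percent of the charge, up and down.

* the exponent of [G] in the starting rate at the charge of the Thursday's run (at the point where two percent of the J have become E)
* the exponent of [X] in the starting rate at the charge of the Thursday's run (at the point where two percent of the J have become E)
* E in the Tuesday's run at 36 h, as a share of the J charged

Thursday's flask reads 26.8 mM of E at its last point, from 80.0 mM of J, so I take G to have a lifetime. I reckon with the reach ρ, the exponent of a pseudo-first-order loss of X: the natural log of the X charged over the X left at the stall, for which I take the last reading. E at the stall is then the X charged times one minus exp(−ρ).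

Now the numbers in turn. Time matters little if Tuesday's flask dies as Thursday's does: Thursday's lifetime, last reading over early slope, is 8.53 h, so 36 h is 4.22 lifetimes, which leaves 1.47% of the working G in Thursday's flask if the decay is exponential. J matters little between these two flasks: Monday's flask holds 240 mM against Thursday's 80.0 mM, yet its reach reads 0.318 against 0.363. G matters strongly: Wednesday's flask, with twice Thursday's G, reaches 0.806, but Tuesday's G equals Thursday's, so I need no law in G. X enters directly, and its charge is given. The scatter of one reading moves Thursday's reach by 0.0131, and a shift of that size moves Tuesday's reckoned stall by about 4.00 mM of E.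

So the number itself: Saturday's flask reads 0.313, and the mean over Thursday's, Saturday's and Monday's flasks, each at 4.00 mM of G, is 0.332, the reach. With 440 mM of X, Tuesday's flask should stall at 124 mM, or 31.0% of its J.

The forecast says 30% (20% to 40%), slightly less than mine, with orders 1.15 in G and 0.85 in X. One of its grounds: “All runs stall well before reagents run out, so the catalyst is dying.”

Tuesday's flask gives 32.4% of the J charged at 36 h, and the starting orders at Thursday's charge come to 1.7 in G and 1.1 in X.

    G + J ⇌ GJ, settled at all times (5.260 M⁻¹)
    GJ + X → E + G + Q (56.52 M⁻¹ h⁻¹)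
    G + Rx → Jo
    GJ → Jo + J (0.4032 h⁻¹)

Rx takes 1.51 mM of G at once, so the G left to work at the start is 2.49 mM in Thursday's flask against 6.49 mM in Wednesday's, a ratio of 2.61. My reach of 0.332, multiplied by that ratio, becomes 0.864 for Wednesday's flask and puts its stall at 50.9 mM of E.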